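All runs are calculated on assumed constants.

The vessel is closed, stirred and isothermal, with X held at constant pressure above it. The meeting had before it these charges and readings:

the same everywhere: E 0.050 M; X 3.5 mM (held)

| charge | Q | remark | time |
|---|---|---|---|
| zeta | 0.085 M | run made earlier |  |
| delta | 0.24 M | run made earlier |  |
| spring | 0.0750 M |  | 10 min |
| dusk | 0.170 M |  | 10 min |
| dawn | 0.110 M |  | 10 min |

| run | time / min | E / % | Z / % | G / % |
|---|---|---|---|---|
| zeta | 2.00 | 77 | 19 | 0 |
| zeta | 4.00 | 64 | 33 | 9 |
| zeta | 6.00 | 44 | 40 | 17 |
| zeta | 8.00 | 33 | 40 | 27 |
| zeta | 10.0 | 24 | 39 | 39 |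
| delta | 0.833 | 91 | 7 | 0 |
| delta | 1.50 | 86 | 11 | 0 |
| delta | 3.00 | 77 | 18 | 6 |
| delta | 5.00 | 62 | 25 | 20 |
| delta | 10.0 | 29 | 17 | 51 |

(readings scatter by 1.5 percentage points)

- at the start none of J is dissolved
- the analysis behind the earlier runs scatters by 1.5 percentage points, standard deviation
- what may be going on: E + J -> Z; J + Q -> D; Z + D -> G; 2 D -> L; X <-> J

1. which of these there is most of at the end, counted by the E in it, spring (Z / E / G)
2. which of these there is most of at the end, counted by the E in it, dusk (Z / E / G)
3. which of these there is most of at the end, counted by the E in it, dawn (Z / E / G)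
4. final amount of the leader among these, as a percentage of the E charged, in spring
5. final amount of the leader among these, as a percentage of the E charged, in dusk
6. final amount of the leader among these, as a percentage of the E charged, in dawn

The analyst opened with the proposed scheme: J dissolves from X, J turns E into Z and Q into D, Z meets D to give G, and two D give L. She therefore proposed counting turnovers. Each E lost has taken a first turn to Z, and has taken a second turn if it stands as G.

At 10.0 min, she reported, zeta held G 39 % and Z 39 %, a value of 0.500 for G divided by G plus Z, while delta gave 0.750. She named this ratio the finished share, the conversion of the intermediate Z, and noted that G leads Z wherever it stands above 0.5.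

E left at that time was 24 % in zeta and 29 % in delta, about 26.5 % on average. If the new flasks leave about as much, she reckoned, the larger of Z and G holds about 36.8 % or more, so she put the contest between those two.

Drawing a straight line through Q, she reckoned finished shares of 0.484 for spring, 0.540 for dawn and 0.637 for dusk. That puts Z ahead in spring at 37.9 %, and G ahead in dawn at 39.7 % and in dusk at 46.8 %.

The chair cautioned that the tie in zeta sits within the scatter of 1.5 percentage points, and that spring's margin of 2.4 points is little larger, so spring is the close call.

The forecaster named the same leaders with higher amounts, holding that “G therefore saturates with Q”: Z at 41 % in spring, G at 44 % in dawn and G at 49 % in dusk.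

    E + J → Z (k = 46.0 /M/min)
    J + Q → D (k = 120 /M/min)
    Z + D → G (k = 2.10 /M/min)
    2 D → L (k = 0.120 /M/min)
    X ⇌ J, rate k5*(csat - [J]) (kL = 31.0 /min)

The flasks gave Z at 41.9 % in spring, G at 42.1 % in dawn and G at 49.4 % in dusk. The finished shares came to 0.451 in spring, 0.561 in dawn and 0.677 in dusk. The gap in Z between dusk and spring comes from the difference in the concentration of Q: the dusk flask stands at 23.5 % Z, and with that difference taken away, its Q set back to spring's, it stands at 41.9 %. The same dusk charge read at 2.5 min has a finished share of 0.138, with Z at 19.6 %, G at 3.13 % and E leading at 77.2 %.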